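With the cyclohexene numbered C1 (ring A aroyl), C2 (ring B), C3=C4(Me), C5, C6 (ring C), the route rests on the C1–C6 disconnection. It exploits the fact that the ketone carbon on C1 and the ring B oxygen ortho to C2 can be joined as a six-membered aryl lactone, making C1 the α-carbon of a 3,4-dihydrocoumarin. In one operation the lactone's silyl ketene acetal captures the ring C benzylic cation at C6: this closes the cyclohexene, forces the cis C1/C2 fusion and sets C1 and C6 from C2. The precursor is a (4R)-4-alkenyldihydrocoumarin whose Z-trisubstituted alkene chain ends in a 2,4-dialkoxyphenyl carbinol; the ring A aryllithium later opens the lactone.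

Key step: step 9

Remarks on the chemistry
- The carbinol carbon of 9–14 is carried as both configurations (left undefined in the SMILES), because it becomes the planar cation in step 9.
- Checked configurations: target (1R,2S,6S) in the cyclohexene numbering above; precursor 13 is 4R; lactone 15 is 6aR,7S,10aS; the alkene of 13 is Z.
- The ring B ketone stays masked through step 9, since a free o-acyloxyacetophenone would suffer Baker–Venkataraman acyl transfer with the amide base. To keep the dioxolane and MOM acetals from competing with the benzylic silyl ether, the amine is stripped and only catalytic Me3SiOTf is used at −78 °C.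
- (R,R)-Ph-bod* is (1R,4R)-2,5-diphenylbicyclo[2.2.2]octa-2,5-diene. The sense of induction in step 8 is assigned by analogy with aryl additions to coumarins; the antipodal diene is used if a test run shows the 4S sense.

**Ring B coumarin**

Step 1
Reactants: 1 2',4'-dihydroxyacetophenone
Product: 2 3-acetyl-2,6-dihydroxybenzaldehyde
Conditions: hexamethylenetetramine, CF3CO2H, 90 °C; then 3 M aq HCl, 60 °C
Reagents that add atoms: hexamethylenetetramine C1N2CN3CN1CN(C2)C3; water O
Why: Duff formylation (electrophilic substitution by an iminium ion from hexamethylenetetramine, then hydrolysis) should take the position between the two hydroxyls, which is ortho to both and meta to the acetyl group.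

Step 2
Reactants: 2 3-acetyl-2,6-dihydroxybenzaldehyde
Product: 3 3-acetyl-2-hydroxy-6-(methoxymethoxy)benzaldehyde
Conditions: MOMCl (1.1 equiv), K2CO3, acetone, 0 °C to rt
Reagents that add atoms: chloromethyl methyl ether COCCl
Why: Williamson-type O-alkylation should take the hydroxyl para to the acetyl group, because the other hydroxyl is flanked by, and hydrogen-bonded to, both carbonyl groups.

Step 3
Reactants: 3 3-acetyl-2-hydroxy-6-(methoxymethoxy)benzaldehyde
Product: 5 8-acetyl-5-(methoxymethoxy)-2H-chromen-2-one, via ethyl cinnamate 4 (not isolated)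
Conditions: Ph3P=CHCO2Et (1.1 equiv), toluene, rt; then PhNEt2, 200 °C
Reagents that add atoms: ethyl (triphenylphosphoranylidene)acetate CCOC(=O)C=P(c1ccccc1)(c1ccccc1)c1ccccc1
Why: Wittig olefination of the aldehyde (the stabilised ylide leaves the hindered aryl ketone alone at rt), then thermal E/Z isomerisation and lactonisation onto the only free phenol, is the standard coumarin synthesis from salicylaldehydes and places the lactone oxygen next to the acetyl-bearing carbon.

Step 4
Reactants: 5 8-acetyl-5-(methoxymethoxy)-2H-chromen-2-one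
Product: 6 5-(methoxymethoxy)-8-(2-methyl-1,3-dioxolan-2-yl)-2H-chromen-2-one
Conditions: (Me3SiOCH2)2, Me3SiOTf (5 mol%), CH2Cl2, −78 to −20 °C; pyridine quench
Reagents that add atoms: 1,2-bis(trimethylsilyloxy)ethane C[Si](C)(C)OCCO[Si](C)(C)C
Why: Noyori ketalisation masks the ketone under aprotic, low-temperature conditions that should leave the aryl MOM ether and the coumarin untouched, and the mask is needed against the amide base of step 9 and the aryllithium of step 14.

**Ring C boronate**

Step 5
Reactants: 7 2,4-dihydroxybenzaldehyde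
Product: 8 2,4-bis(methoxymethoxy)benzaldehyde
Conditions: MOMCl (3 equiv), iPr2NEt, CH2Cl2, 0 to 40 °C
Reagents that add atoms: chloromethyl methyl ether COCCl
Why: Williamson-type O-alkylation of both phenols, the chelated ortho hydroxyl reacting under the forcing excess of reagent.

Step 6
Reactants: 8 2,4-bis(methoxymethoxy)benzaldehyde
Product: 9 rac-1-[2,4-bis(methoxymethoxy)phenyl]-3-methylbut-3-en-1-ol
Conditions: 2-methylallylmagnesium chloride, THF, −78 °C; aq NH4Cl
Reagents that add atoms: 2-methylallylmagnesium chloride CC(=C)C[Mg]Cl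
Why: Grignard 1,2-addition to the aldehyde; the carbinol centre is formed racemic on purpose because it is destroyed in step 9.

Step 7
Reactants: 9 rac-1-[2,4-bis(methoxymethoxy)phenyl]-3-methylbut-3-en-1-ol
Product: 12 rac-6-[2,4-bis(methoxymethoxy)phenyl]-4-methyl-5,6-dihydro-2H-1,2-oxaborinin-2-ol, via mixed boronate 10 (not isolated), via cyclic butyl boronate 11 (not isolated)
Conditions: CH2=CHB(OBu)2, toluene, 40 °C under reduced pressure; second-generation Grubbs catalyst (5 mol%), CH2Cl2, 40 °C; H2O work-up, Et3N-deactivated silica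
Reagents that add atoms: dibutyl vinylboronate C=CB(OCCCC)OCCCC; water O
Why: Transesterification ties the vinylboron unit to the carbinol oxygen and ring-closing metathesis (boron-tethered, with loss of ethene) then forms the six-membered alkenylboronate, in which boron and the CH2 group are necessarily cis on the trisubstituted double bond.

**Coupling and key step**

Step 8
Reactants: 6 5-(methoxymethoxy)-8-(2-methyl-1,3-dioxolan-2-yl)-2H-chromen-2-one; 12 rac-6-[2,4-bis(methoxymethoxy)phenyl]-4-methyl-5,6-dihydro-2H-1,2-oxaborinin-2-ol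
Product: 13 (4R)-4-[(1Z)-4-[2,4-bis(methoxymethoxy)phenyl]-4-hydroxy-2-methylbut-1-en-1-yl]-5-(methoxymethoxy)-8-(2-methyl-1,3-dioxolan-2-yl)-3,4-dihydro-2H-chromen-2-one (both carbinol epimers)
Conditions: Rh(acac)(C2H4)2 (5 mol%), (R,R)-Ph-bod* (6 mol%), 12 (2.5 equiv), dioxane/H2O 10:1, 60 °C
Reagents that add atoms: none
Why: Hayashi–Miyaura rhodium-catalysed asymmetric 1,4-addition, in which the alkenyl group passes from boron to rhodium with retention (so the Z geometry is kept) and the chiral diene directs it to the C4 face that gives the 4R centre, which is C2 of the target.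

Step 9
Reactants: 13 (4R)-4-[(1Z)-4-[2,4-bis(methoxymethoxy)phenyl]-4-hydroxy-2-methylbut-1-en-1-yl]-5-(methoxymethoxy)-8-(2-methyl-1,3-dioxolan-2-yl)-3,4-dihydro-2H-chromen-2-one
Product: 15 (6aR,7S,10aS)-7-[2,4-bis(methoxymethoxy)phenyl]-1-(methoxymethoxy)-9-methyl-4-(2-methyl-1,3-dioxolan-2-yl)-6a,7,8,10a-tetrahydro-6H-benzo[c]chromen-6-one, via bis-silyl ketene acetal 14 (not isolated)
Conditions: Me3SiCl (5 equiv), LiN(SiMe3)2 (2.4 equiv), THF, −78 °C; strip volatiles, pentane, filter; Me3SiOTf (0.2 equiv), CH2Cl2 (5 mM), −78 °C; aq NaHCO3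
Reagents that add atoms: none
Why: LiN(SiMe3)2 with Me3SiCl present silylates the carbinol and traps the lactone enolate as its silyl ketene acetal 14 before the aryl ester enolate can fragment; after the amine is stripped, catalytic Me3SiOTf ionises the C6–OSiMe3 bond to a cation stabilised by the ortho and para oxygens of ring C, the ketene acetal carbon C1 attacks it, and the silyl group leaves as (Me3Si)2O with return of the catalyst. The closest known reaction type is the Lewis-acid-mediated SN1 alkylation of silyl enol ethers and ketene acetals by benzylic electrophiles (Mukaiyama/Reetz type), here run intramolecularly. The cyclohexene closes in a 6-(enolexo)-exo-trig mode onto the cationic carbon. C1 (C6a of 15) is controlled by C2 (C10a): the four-atom tether with its Z double bond hangs from one face of the nearly planar lactone ring and can reach the C1 p-orbital only from that face, so the new ring is cis-fused; C6 (C7 of 15) is controlled by a half-chair transition state in which ring C points away from the ketene acetal carbon and its silyloxy group, which should give trans C1/C6 whatever the carbinol configuration. The step needs C–C bond formation to outrun loss of a C5 proton (conjugated diene) and opening of the dioxolane or MOM acetals; intramolecularity, the high stability of the 2,4-dialkoxybenzylic cation, the absence of base, −78 °C and high dilution are there to secure this.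

**Ring A bromide**

Step 10
Reactants: 16 5-bromobenzene-1,3-diol
Product: 17 5-bromo-2-iodobenzene-1,3-diol
Conditions: I2, NaHCO3, H2O/THF, 0 °C
Reagents that add atoms: iodine II
Why: Electrophilic iodination of the resorcinol under bicarbonate buffer should take the position between the two hydroxyls, the other two ring positions being flanked by bromine.

Step 11
Reactants: 17 5-bromo-2-iodobenzene-1,3-diol
Product: 18 5-bromo-2-iodo-1,3-bis(methoxymethoxy)benzene
Conditions: MOMCl, iPr2NEt, CH2Cl2, 0 °C to rt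
Reagents that add atoms: chloromethyl methyl ether COCCl
Why: Williamson-type O-alkylation of both phenols.

Step 12
Reactants: 18 5-bromo-2-iodo-1,3-bis(methoxymethoxy)benzene
Product: 20 5-bromo-1,3-bis(methoxymethoxy)-2-(3-methylbut-2-en-1-yl)benzene, via arylmagnesium chloride 19 (not isolated)
Conditions: iPrMgCl·LiCl, THF, −40 °C; CuI (10 mol%), prenyl bromide, −40 to 0 °C
Reagents that add atoms: 1-bromo-3-methylbut-2-ene CC(C)=CCBr
Why: Iodine–magnesium exchange is much faster than bromine–magnesium exchange and gives a Grignard reagent chelated by both MOM ethers, whose copper-catalysed allylic substitution on prenyl bromide occurs at the primary carbon (SN2) to give the linear prenyl group.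

**Ring D aldehyde**

Step 13
Reactants: 21 4-hydroxybenzaldehyde
Product: 22 4-(methoxymethoxy)benzaldehyde
Conditions: MOMCl, iPr2NEt, CH2Cl2, 0 °C to rt
Reagents that add atoms: chloromethyl methyl ether COCCl
Why: Williamson-type O-alkylation of the phenol.

**Endgame**

Step 14
Reactants: 15 (6aR,7S,10aS)-7-[2,4-bis(methoxymethoxy)phenyl]-1-(methoxymethoxy)-9-methyl-4-(2-methyl-1,3-dioxolan-2-yl)-6a,7,8,10a-tetrahydro-6H-benzo[c]chromen-6-one; 20 5-bromo-1,3-bis(methoxymethoxy)-2-(3-methylbut-2-en-1-yl)benzene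
Product: 25 [(1R,2S,6S)-2-[3-acetyl-2-hydroxy-6-(methoxymethoxy)phenyl]-6-[2,4-bis(methoxymethoxy)phenyl]-4-methylcyclohex-3-en-1-yl][3,5-bis(methoxymethoxy)-4-(3-methylbut-2-en-1-yl)phenyl]methanone, via aryllithium 23 (not isolated), via dioxolane ketone 24 (not isolated)
Conditions: 20 (1.15 equiv), t-BuLi (2.3 equiv), THF, −78 °C; add 15, −78 °C; then 1 M aq HCl, THF, 0 °C to rt
Reagents that add atoms: water O
Why: Bromine–lithium exchange gives the aryllithium, which adds once to the aryl lactone (acyl substitution with the ring B phenoxide as leaving group, the hindered ketone and near-stoichiometric charge at −78 °C guarding against a second addition or enolisation at C1), and the dilute acid of the work-up hydrolyses the phenol-assisted dioxolane while the aryl MOM ethers should survive.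

Step 15
Reactants: 25 [(1R,2S,6S)-2-[3-acetyl-2-hydroxy-6-(methoxymethoxy)phenyl]-6-[2,4-bis(methoxymethoxy)phenyl]-4-methylcyclohex-3-en-1-yl][3,5-bis(methoxymethoxy)-4-(3-methylbut-2-en-1-yl)phenyl]methanone; 22 4-(methoxymethoxy)benzaldehyde
Product: 26 [(1R,2S,6S)-6-[2,4-bis(methoxymethoxy)phenyl]-2-[2-hydroxy-3-[3-hydroxy-3-[4-(methoxymethoxy)phenyl]propanoyl]-6-(methoxymethoxy)phenyl]-4-methylcyclohex-3-en-1-yl][3,5-bis(methoxymethoxy)-4-(3-methylbut-2-en-1-yl)phenyl]methanone (both epimers at the new carbinol)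
Conditions: LiN(SiMe3)2 (2.5 equiv), THF, −78 °C; 22 (1.5 equiv), −78 to −40 °C; AcOH quench at −78 °C
Reagents that add atoms: none
Why: Aldol addition in which the base deprotonates the phenol and then, kinetically, the unhindered acetyl methyl rather than the hindered C1 methine, and the dianion adds to the aldehyde; the new carbinol centre is formed as a mixture and is removed in step 16.

Step 16
Reactants: 26 [(1R,2S,6S)-6-[2,4-bis(methoxymethoxy)phenyl]-2-[2-hydroxy-3-[3-hydroxy-3-[4-(methoxymethoxy)phenyl]propanoyl]-6-(methoxymethoxy)phenyl]-4-methylcyclohex-3-en-1-yl][3,5-bis(methoxymethoxy)-4-(3-methylbut-2-en-1-yl)phenyl]methanone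
Product: 27 target
Conditions: HCl (1.25 M in MeOH), THF, 40 °C
Reagents that add atoms: none
Why: Acid-catalysed acetal exchange with methanol removes the six MOM groups, and the same acid dehydrates the benzylic β-hydroxy ketone (E1 through the p-oxybenzyl cation) to the thermodynamically favoured E-enone, the mild temperature being chosen so that the prenyl group, the 2'-hydroxychalcone and C1 are left alone.

**Compound list**

1 | 2',4'-dihydroxyacetophenone | CC(=O)c1ccc(O)cc1O | starting material
2 | 3-acetyl-2,6-dihydroxybenzaldehyde | O=Cc1c(O)ccc(C(C)=O)c1O | intermediate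
3 | 3-acetyl-2-hydroxy-6-(methoxymethoxy)benzaldehyde | O=Cc1c(OCOC)ccc(C(C)=O)c1O | intermediate
4 | ethyl (2E)-3-[3-acetyl-2-hydroxy-6-(methoxymethoxy)phenyl]prop-2-enoate | CCOC(=O)/C=C/c1c(OCOC)ccc(C(C)=O)c1O | intermediate (not isolated)
5 | 8-acetyl-5-(methoxymethoxy)-2H-chromen-2-one | O=C1C=Cc2c(OCOC)ccc(C(C)=O)c2O1 | intermediate
6 | 5-(methoxymethoxy)-8-(2-methyl-1,3-dioxolan-2-yl)-2H-chromen-2-one | O=C1C=Cc2c(OCOC)ccc(C3(C)OCCO3)c2O1 | intermediate
7 | 2,4-dihydroxybenzaldehyde | O=Cc1ccc(O)cc1O | starting material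
8 | 2,4-bis(methoxymethoxy)benzaldehyde | O=Cc1ccc(OCOC)cc1OCOC | intermediate
9 | rac-1-[2,4-bis(methoxymethoxy)phenyl]-3-methylbut-3-en-1-ol | C=C(C)CC(O)c1ccc(OCOC)cc1OCOC | intermediate
10 | butyl 1-[2,4-bis(methoxymethoxy)phenyl]-3-methylbut-3-en-1-yl ethenylboronate | C=CB(OCCCC)OC(CC(C)=C)c1ccc(OCOC)cc1OCOC | intermediate (not isolated)
11 | 6-[2,4-bis(methoxymethoxy)phenyl]-2-butoxy-4-methyl-5,6-dihydro-2H-1,2-oxaborinine | CCCCOB1C=C(C)CC(c2ccc(OCOC)cc2OCOC)O1 | intermediate (not isolated)
12 | rac-6-[2,4-bis(methoxymethoxy)phenyl]-4-methyl-5,6-dihydro-2H-1,2-oxaborinin-2-ol | OB1C=C(C)CC(c2ccc(OCOC)cc2OCOC)O1 | intermediate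
13 | (4R)-4-[(1Z)-4-[2,4-bis(methoxymethoxy)phenyl]-4-hydroxy-2-methylbut-1-en-1-yl]-5-(methoxymethoxy)-8-(2-methyl-1,3-dioxolan-2-yl)-3,4-dihydro-2H-chromen-2-one, both carbinol epimers | O=C1C[C@H](/C=C(C)\CC(O)c2ccc(OCOC)cc2OCOC)c2c(OCOC)ccc(C3(C)OCCO3)c2O1 | intermediate (key-step precursor)
14 | (4S)-4-[(1Z)-4-[2,4-bis(methoxymethoxy)phenyl]-2-methyl-4-(trimethylsilyloxy)but-1-en-1-yl]-5-(methoxymethoxy)-8-(2-methyl-1,3-dioxolan-2-yl)-2-(trimethylsilyloxy)-4H-chromene (same spatial arrangement at C4 as 13) | C[Si](C)(C)OC1=C[C@H](/C=C(C)\CC(O[Si](C)(C)C)c2ccc(OCOC)cc2OCOC)c2c(OCOC)ccc(C3(C)OCCO3)c2O1 | intermediate (not isolated)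
15 | (6aR,7S,10aS)-7-[2,4-bis(methoxymethoxy)phenyl]-1-(methoxymethoxy)-9-methyl-4-(2-methyl-1,3-dioxolan-2-yl)-6a,7,8,10a-tetrahydro-6H-benzo[c]chromen-6-one | O=C1[C@H]2[C@@H](c3c(OCOC)ccc(C4(C)OCCO4)c3O1)C=C(C)C[C@@H]2c2ccc(OCOC)cc2OCOC | intermediate (key-step product)
16 | 5-bromobenzene-1,3-diol | Oc1cc(O)cc(Br)c1 | starting material
17 | 5-bromo-2-iodobenzene-1,3-diol | Oc1cc(Br)cc(O)c1I | intermediate
18 | 5-bromo-2-iodo-1,3-bis(methoxymethoxy)benzene | COCOc1cc(Br)cc(OCOC)c1I | intermediate
19 | [4-bromo-2,6-bis(methoxymethoxy)phenyl]magnesium chloride | COCOc1cc(Br)cc(OCOC)c1[Mg]Cl | intermediate (not isolated)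
20 | 5-bromo-1,3-bis(methoxymethoxy)-2-(3-methylbut-2-en-1-yl)benzene | COCOc1cc(Br)cc(OCOC)c1CC=C(C)C | intermediate
21 | 4-hydroxybenzaldehyde | O=Cc1ccc(O)cc1 | starting material
22 | 4-(methoxymethoxy)benzaldehyde | O=Cc1ccc(OCOC)cc1 | intermediate
23 | [3,5-bis(methoxymethoxy)-4-(3-methylbut-2-en-1-yl)phenyl]lithium | [Li]c1cc(OCOC)c(CC=C(C)C)c(OCOC)c1 | intermediate (not isolated)
24 | [(1R,2S,6S)-6-[2,4-bis(methoxymethoxy)phenyl]-2-[2-hydroxy-6-(methoxymethoxy)-3-(2-methyl-1,3-dioxolan-2-yl)phenyl]-4-methylcyclohex-3-en-1-yl][3,5-bis(methoxymethoxy)-4-(3-methylbut-2-en-1-yl)phenyl]methanone | CC(C)=CCc1c(OCOC)cc(C(=O)[C@H]2[C@@H](c3c(OCOC)ccc(C4(C)OCCO4)c3O)C=C(C)C[C@@H]2c2ccc(OCOC)cc2OCOC)cc1OCOC | intermediate (not isolated)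
25 | [(1R,2S,6S)-2-[3-acetyl-2-hydroxy-6-(methoxymethoxy)phenyl]-6-[2,4-bis(methoxymethoxy)phenyl]-4-methylcyclohex-3-en-1-yl][3,5-bis(methoxymethoxy)-4-(3-methylbut-2-en-1-yl)phenyl]methanone | CC(C)=CCc1c(OCOC)cc(C(=O)[C@H]2[C@@H](c3c(OCOC)ccc(C(C)=O)c3O)C=C(C)C[C@@H]2c2ccc(OCOC)cc2OCOC)cc1OCOC | intermediate
26 | [(1R,2S,6S)-6-[2,4-bis(methoxymethoxy)phenyl]-2-[2-hydroxy-3-[3-hydroxy-3-[4-(methoxymethoxy)phenyl]propanoyl]-6-(methoxymethoxy)phenyl]-4-methylcyclohex-3-en-1-yl][3,5-bis(methoxymethoxy)-4-(3-methylbut-2-en-1-yl)phenyl]methanone, both epimers at the new carbinol | CC(C)=CCc1c(OCOC)cc(C(=O)[C@H]2[C@@H](c3c(OCOC)ccc(C(=O)CC(O)c4ccc(OCOC)cc4)c3O)C=C(C)C[C@@H]2c2ccc(OCOC)cc2OCOC)cc1OCOC | intermediate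
27 | target | CC(C)=CCc1c(O)cc(C(=O)[C@H]2[C@@H](c3c(O)ccc(C(=O)/C=C/c4ccc(O)cc4)c3O)C=C(C)C[C@@H]2c2ccc(O)cc2O)cc1O | target

**Step count**

Total: 16 steps. Longest linear sequence: 9 steps (steps 1, 2, 3, 4, 8, 9, 14, 15, 16).

**Steps most likely to fail**

Step 9. The cation may lose a C5 proton to give a conjugated diene, the silyl triflate may open the dioxolane or MOM acetals in competition, or the two faces of the cationic carbon may not be distinguished well enough. The fallback sets out from 13 (with aryllithium 23 made from 20 as in step 14) and comes back at 25. It installs ring A first and lets an acid-generated cyclic enol ether, not a base-generated ketene acetal, be the nucleophile. Compound 13 is treated with 23 (2.3 equiv, the first equivalent being spent on the carbinol; THF, −78 °C) to give the ring-opened hydroxy ketone (3R,4Z)-7-[2,4-bis(methoxymethoxy)phenyl]-1-[3,5-bis(methoxymethoxy)-4-(3-methylbut-2-en-1-yl)phenyl]-7-hydroxy-3-[2-hydroxy-6-(methoxymethoxy)-3-(2-methyl-1,3-dioxolan-2-yl)phenyl]-5-methylhept-4-en-1-one F1. Camphorsulfonic acid (0.2 equiv, CH2Cl2, 0 °C) should then close the ketone and the ring B phenol to a 2-aryl-4H-chromene. Its enol ether carbon, which is C1, captures the benzylic cation released by the same acid, and the ring B oxygen again ties C1 to C2 so the cis relation is kept. Aqueous HCl in THF hydrolyses the resulting oxocarbenium ion and the dioxolane to 25.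

Step 8. The peri MOM ether at C5 shields C4 of an already weakly electrophilic coumarin, so the conjugate addition may be slow and protodeboronation of the alkenylboron reagent may win, or the face selectivity may be low. The fallback sets out from 3 and comes back at 13, using a doubly activated acceptor. Knoevenagel condensation of 3 with diallyl malonate (piperidine, AcOH, EtOH, 70 °C) gives prop-2-en-1-yl 8-acetyl-5-(methoxymethoxy)-2-oxo-2H-chromene-3-carboxylate F2. Ketalisation as in step 4 gives prop-2-en-1-yl 5-(methoxymethoxy)-8-(2-methyl-1,3-dioxolan-2-yl)-2-oxo-2H-chromene-3-carboxylate F3, an alkylidene-malonate-type acceptor. It should accept the alkenyl group of 12 under the catalyst of step 8 at 30 °C to give prop-2-en-1-yl (4S)-4-[(1Z)-4-[2,4-bis(methoxymethoxy)phenyl]-4-hydroxy-2-methylbut-1-en-1-yl]-5-(methoxymethoxy)-8-(2-methyl-1,3-dioxolan-2-yl)-2-oxo-3,4-dihydro-2H-chromene-3-carboxylate F4 (same spatial arrangement at C4 as 13, mixture at C3 and at the carbinol). Pd(PPh3)4 (5 mol%) and morpholine in THF remove the allyl group, and the malonic half-acid decarboxylates on warming to 13.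

Step 15. Proton transfer between the methyl ketone enolate and the C1 ketone may epimerise C1, the aldolate may revert on warming, or the phenoxide-deactivated dianion may add sluggishly. The fallback sets out from 25 and comes back at 26 without any strong base. Soft enolisation (Me3SiOTf, Et3N, CH2Cl2, 0 °C) converts the acetyl group into its silyl enol ether and silylates the phenol, leaving the hindered C1 ketone alone, to give [(1R,2S,6S)-6-[2,4-bis(methoxymethoxy)phenyl]-2-[6-(methoxymethoxy)-2-(trimethylsilyloxy)-3-[1-(trimethylsilyloxy)ethenyl]phenyl]-4-methylcyclohex-3-en-1-yl][3,5-bis(methoxymethoxy)-4-(3-methylbut-2-en-1-yl)phenyl]methanone F5. Mukaiyama aldol addition to 22 (BF3·OEt2, CH2Cl2, −78 °C) and aqueous work-up give 26.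

**Further compounds**

F1 | step 9 | (3R,4Z)-7-[2,4-bis(methoxymethoxy)phenyl]-1-[3,5-bis(methoxymethoxy)-4-(3-methylbut-2-en-1-yl)phenyl]-7-hydroxy-3-[2-hydroxy-6-(methoxymethoxy)-3-(2-methyl-1,3-dioxolan-2-yl)phenyl]-5-methylhept-4-en-1-one | CC(C)=CCc1c(OCOC)cc(C(=O)C[C@H](/C=C(C)\CC(O)c2ccc(OCOC)cc2OCOC)c2c(OCOC)ccc(C3(C)OCCO3)c2O)cc1OCOC
F2 | step 8 | prop-2-en-1-yl 8-acetyl-5-(methoxymethoxy)-2-oxo-2H-chromene-3-carboxylate | C=CCOC(=O)C1=Cc2c(OCOC)ccc(C(C)=O)c2OC1=O
F3 | step 8 | prop-2-en-1-yl 5-(methoxymethoxy)-8-(2-methyl-1,3-dioxolan-2-yl)-2-oxo-2H-chromene-3-carboxylate | C=CCOC(=O)C1=Cc2c(OCOC)ccc(C3(C)OCCO3)c2OC1=O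
F4 | step 8 | prop-2-en-1-yl (4S)-4-[(1Z)-4-[2,4-bis(methoxymethoxy)phenyl]-4-hydroxy-2-methylbut-1-en-1-yl]-5-(methoxymethoxy)-8-(2-methyl-1,3-dioxolan-2-yl)-2-oxo-3,4-dihydro-2H-chromene-3-carboxylate | O=C1C(C(=O)OCC=C)[C@H](/C=C(C)\CC(O)c2ccc(OCOC)cc2OCOC)c2c(OCOC)ccc(C3(C)OCCO3)c2O1
F5 | step 15 | [(1R,2S,6S)-6-[2,4-bis(methoxymethoxy)phenyl]-2-[6-(methoxymethoxy)-2-(trimethylsilyloxy)-3-[1-(trimethylsilyloxy)ethenyl]phenyl]-4-methylcyclohex-3-en-1-yl][3,5-bis(methoxymethoxy)-4-(3-methylbut-2-en-1-yl)phenyl]methanone | CC(C)=CCc1c(OCOC)cc(C(=O)[C@H]2[C@@H](c3c(OCOC)ccc(C(=C)O[Si](C)(C)C)c3O[Si](C)(C)C)C=C(C)C[C@@H]2c2ccc(OCOC)cc2OCOC)cc1OCOC
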